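**Plan** (tetralone numbering; ring A = benzene ring C4a–C8a, ring B = cyclohexanone C1–C4, ring C = pyranone on C5)

- Cuts: O8–benzyl and C3–O (carried as C3–B); ring C back to a 1-ethoxyvinyl group on C5 plus malonyl dichloride, then to a C5 bromide; ring B at C2–C3 and at C4–C4a, leaving an aroyl sulfoxonium ylide and a vinylboronate; ylide back to a methyl ester; C6–phenyl by cross-coupling.
- Forward order: ring A is bought as a 4-bromosalicylate, arylated and turned into the ylide; ring B is annulated onto it in one step; C5 is brominated and ring C is built there; C–B oxidation and debenzylation finish.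
- Enabling feature: the C1 carbonyl of ring B joins C2 (its α-carbon, which can be carried as a sulfoxonium ylide, a metal-carbene precursor) and, through C8a, the position C4a, which is the only ortho C–H of the aryl ketone because C8 bears oxygen. One rhodium centre can therefore hold C4a (by C–H metalation) and C2 (as a carbene) and stitch the two-carbon unit C3–C4 between them.
- Stereochemistry: the single stereocentre C3 is set in the annulation by a chiral cyclopentadienyl rhodium catalyst as a C–B bond and is transferred to C3–OH by stereoretentive oxidation.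

Key step: step 4

Assumption: the sense of induction of the chiral cyclopentadienyl ligand cannot be assigned with certainty in advance; the (R)-ligand is written, and its enantiomer would be used if it delivered the (R)-boronate.

**Step 1**
Reactants: 1 methyl 4-bromo-2-hydroxybenzoate
Product: 2 methyl 2-(benzyloxy)-4-bromobenzoate
Conditions: BnBr, K2CO3, DMF, 60 °C
Reagents that add atoms: benzyl bromide, BrCc1ccccc1
Why: Williamson ether synthesis masks the phenol, which would otherwise undergo O–H insertion with the later ylide and interfere with the rhodium step.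

**Step 2**
Reactants: 2 methyl 2-(benzyloxy)-4-bromobenzoate; 3 phenylboronic acid
Product: 4 methyl 2-(benzyloxy)-4-phenylbenzoate
Conditions: Pd(dppf)Cl2 (3 mol %), K2CO3, 1,4-dioxane/H2O, 90 °C
Reagents that add atoms: none
Why: Suzuki–Miyaura coupling (zerovalent palladium formed in situ) of the aryl bromide para to the ester installs the future C6 phenyl group; no stereocentre is formed.

**Step 3**
Reactants: 4 methyl 2-(benzyloxy)-4-phenylbenzoate; 5 trimethylsulfoxonium iodide
Product: 6 1-[2-(benzyloxy)-4-phenylphenyl]-2-[dimethyl(oxo)-λ6-sulfanylidene]ethan-1-one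
Conditions: KOt-Bu, THF, reflux (methylide pre-formed from 5, then 4 added)
Reagents that add atoms: none
Why: Acylation of dimethylsulfoxonium methylide (Corey–Chaykovsky reagent) by the methyl ester gives the stabilised aroyl sulfoxonium ylide, which brings in the future C2 as a carbene equivalent.

**Step 4**
Reactants: 6 1-[2-(benzyloxy)-4-phenylphenyl]-2-[dimethyl(oxo)-λ6-sulfanylidene]ethan-1-one; 7 2-ethenyl-4,4,5,5-tetramethyl-1,3,2-dioxaborolane
Product: 8 (S)-8-(benzyloxy)-6-phenyl-3-(4,4,5,5-tetramethyl-1,3,2-dioxaborolan-2-yl)-3,4-dihydronaphthalen-1(2H)-one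
Conditions: (R)-CpxRh(C2H4)2 (5 mol %; Cpx = C5H3 ring bridged by two CH2 groups to the 2,2'-positions of (R)-3,3'-dimethoxy-1,1'-binaphthyl), (PhCO2)2 (5 mol %), t-BuCO2H (1 equiv), 7 (2 equiv), (CF3)2CHOH/ClCH2CH2Cl, 40 °C
Reagents that add atoms: none
Why: Proposed new method: the monovalent rhodium precatalyst is oxidised by the peroxide to a trivalent cyclopentadienyl rhodium dicarboxylate that, bound to the ylide carbonyl, cleaves the C6–H bond of the benzoyl ring (future C4a) by carboxylate-assisted metalation; the aryl–rhodium bond then inserts 7 with aryl going to the CH2 terminus and rhodium to the boron-bearing carbon (forming C4–C4a), after which the ylide carbon binds rhodium, loses dimethyl sulfoxide to give a rhodium carbene, the α-boryl alkyl group migrates to the carbene carbon (forming C2–C3), and the rhodium enolate is protonated by pivalic acid in a redox-neutral cycle. The closest known reaction types are the annulation of aroyl sulfoxonium ylides with alkynes to 1-naphthols under trivalent rhodium catalysis, which uses the same C–H metalation, insertion and carbene-migration sequence, and the enantioselective alkene insertions of chiral cyclopentadienyl rhodium catalysts in dihydroisoquinolone synthesis; the insertion regiochemistry is that of Heck reactions of vinylboronates. Ring B closes in the carbene migration, a 1,1-migratory insertion that contracts a seven-membered rhodacycle (Rh, C3, C4, C4a, C8a, C1, C2) to the six-membered carbocycle. The new stereocentre C3 is fixed in the alkene insertion, where the binaphthyl wall of the chiral cyclopentadienyl ligand selects the enantioface of the coordinated vinylboronate, and it is kept in the carbene migration, which proceeds with retention at the migrating carbon. The step needs site selectivity, secured because the second ortho position carries the benzyloxy group; insertion regioselectivity, secured by α-boryl stabilisation of the carbon–rhodium bond; and capture of the alkyl–rhodium intermediate before β-hydride elimination, secured by the ylide held next to the metal in the same molecule. Boron stands in for oxygen at C3 because a β-boryl ketone, unlike a β-acyloxy or β-alkoxy ketone, cannot eliminate to a 1-naphthol under the warm, acidic conditions; it is exchanged for hydroxyl with retention in step 8.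

**Step 5**
Reactants: 8 (S)-8-(benzyloxy)-6-phenyl-3-(4,4,5,5-tetramethyl-1,3,2-dioxaborolan-2-yl)-3,4-dihydronaphthalen-1(2H)-one
Product: 9 (S)-8-(benzyloxy)-5-bromo-6-phenyl-3-(4,4,5,5-tetramethyl-1,3,2-dioxaborolan-2-yl)-3,4-dihydronaphthalen-1(2H)-one
Conditions: NBS (1.05 equiv), MeCN, 0 °C to rt, dark
Reagents that add atoms: N-bromosuccinimide, O=C1CCC(=O)N1Br
Why: Electrophilic aromatic bromination should go to C5, which is para to the benzyloxy group and ortho to the ring-B methylene, whereas the only other free position, C7, is wedged between benzyloxy and phenyl; the alkylboronate and the ketone are inert to NBS in acetonitrile.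

**Step 6**
Reactants: 9 (S)-8-(benzyloxy)-5-bromo-6-phenyl-3-(4,4,5,5-tetramethyl-1,3,2-dioxaborolan-2-yl)-3,4-dihydronaphthalen-1(2H)-one; 10 tributyl(1-ethoxyethenyl)stannane
Product: 11 (S)-8-(benzyloxy)-5-(1-ethoxyethenyl)-6-phenyl-3-(4,4,5,5-tetramethyl-1,3,2-dioxaborolan-2-yl)-3,4-dihydronaphthalen-1(2H)-one
Conditions: PdCl2(PPh3)2 (5 mol %), toluene, 100 °C
Reagents that add atoms: none
Why: Stille coupling (the divalent palladium precatalyst is reduced in situ to zerovalent palladium) transfers the 1-ethoxyvinyl group to the hindered aryl bromide under neutral conditions that leave the secondary alkylboronate and the ketone untouched.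

**Step 7**
Reactants: 11 (S)-8-(benzyloxy)-5-(1-ethoxyethenyl)-6-phenyl-3-(4,4,5,5-tetramethyl-1,3,2-dioxaborolan-2-yl)-3,4-dihydronaphthalen-1(2H)-one; 12 propanedioyl dichloride (malonyl dichloride)
Product: 14 (S)-8-(benzyloxy)-5-(4-hydroxy-2-oxo-2H-pyran-6-yl)-6-phenyl-3-(4,4,5,5-tetramethyl-1,3,2-dioxaborolan-2-yl)-3,4-dihydronaphthalen-1(2H)-one, via enol-ether acyl chloride 13 (not isolated)
Conditions: 12 (1.5 equiv), CH2Cl2, −78 °C to rt
Reagents that add atoms: none
Why: C-Acylation of the electron-rich enol ether by malonyl dichloride, then lactonisation of the acid chloride through the ether oxygen with loss of chloroethane (the enol ether/malonyl dichloride route to 4-hydroxy-2-pyranones), builds ring C; the boronate is indifferent to the hydrogen chloride released.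

**Step 8**
Reactants: 14 (S)-8-(benzyloxy)-5-(4-hydroxy-2-oxo-2H-pyran-6-yl)-6-phenyl-3-(4,4,5,5-tetramethyl-1,3,2-dioxaborolan-2-yl)-3,4-dihydronaphthalen-1(2H)-one
Product: 16 (S)-8-(benzyloxy)-3-hydroxy-5-(4-hydroxy-2-oxo-2H-pyran-6-yl)-6-phenyl-3,4-dihydronaphthalen-1(2H)-one, via borate ester 15 (not isolated)
Conditions: NaBO3·4H2O (3 equiv), THF/H2O, rt; aq. NaH2PO4 work-up
Reagents that add atoms: sodium perborate (NaBO3, used as the tetrahydrate), [Na+].[O-]OB=O
Why: Perborate oxidation of the secondary alkylboronate proceeds by 1,2-migration of C3 from boron to oxygen with retention, so the (S) configuration set in step 4 passes to the carbinol; the weakly basic medium and the still-protected phenol should avoid β-elimination and Dakin-type oxidation.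

**Step 9**
Reactants: 16 (S)-8-(benzyloxy)-3-hydroxy-5-(4-hydroxy-2-oxo-2H-pyran-6-yl)-6-phenyl-3,4-dihydronaphthalen-1(2H)-one
Product: 17 wailupemycin F, (S)-3,8-dihydroxy-5-(4-hydroxy-2-oxo-2H-pyran-6-yl)-6-phenyl-3,4-dihydronaphthalen-1(2H)-one
Conditions: H2 (1 atm), 10% Pd on carbon, EtOAc, rt
Reagents that add atoms: none
Why: Hydrogenolysis of the aryl benzyl ether under neutral conditions frees the C8 phenol without exposing the β-hydroxy ketone to acid or base, giving the target with C3 unchanged.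

**Compound list**

1 | methyl 4-bromo-2-hydroxybenzoate | COC(=O)c1ccc(Br)cc1O | starting material
2 | methyl 2-(benzyloxy)-4-bromobenzoate | COC(=O)c1ccc(Br)cc1OCc1ccccc1 | intermediate
3 | phenylboronic acid | OB(O)c1ccccc1 | starting material
4 | methyl 2-(benzyloxy)-4-phenylbenzoate | COC(=O)c1ccc(-c2ccccc2)cc1OCc1ccccc1 | intermediate
5 | trimethylsulfoxonium iodide | C[S+](C)(C)=O.[I-] | starting material
6 | 1-[2-(benzyloxy)-4-phenylphenyl]-2-[dimethyl(oxo)-λ6-sulfanylidene]ethan-1-one | CS(C)(=O)=CC(=O)c1ccc(-c2ccccc2)cc1OCc1ccccc1 | intermediate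
7 | 2-ethenyl-4,4,5,5-tetramethyl-1,3,2-dioxaborolane (vinylboronic acid pinacol ester) | C=CB1OC(C)(C)C(C)(C)O1 | starting material
8 | (S)-8-(benzyloxy)-6-phenyl-3-(4,4,5,5-tetramethyl-1,3,2-dioxaborolan-2-yl)-3,4-dihydronaphthalen-1(2H)-one | O=C1C[C@@H](B3OC(C)(C)C(C)(C)O3)Cc2c1c(OCc1ccccc1)cc(-c1ccccc1)c2 | intermediate
9 | (S)-8-(benzyloxy)-5-bromo-6-phenyl-3-(4,4,5,5-tetramethyl-1,3,2-dioxaborolan-2-yl)-3,4-dihydronaphthalen-1(2H)-one | O=C1C[C@@H](B3OC(C)(C)C(C)(C)O3)Cc2c1c(OCc1ccccc1)cc(-c1ccccc1)c2Br | intermediate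
10 | tributyl(1-ethoxyethenyl)stannane | CCCC[Sn](CCCC)(CCCC)C(=C)OCC | starting material
11 | (S)-8-(benzyloxy)-5-(1-ethoxyethenyl)-6-phenyl-3-(4,4,5,5-tetramethyl-1,3,2-dioxaborolan-2-yl)-3,4-dihydronaphthalen-1(2H)-one | O=C1C[C@@H](B3OC(C)(C)C(C)(C)O3)Cc2c1c(OCc1ccccc1)cc(-c1ccccc1)c2C(=C)OCC | intermediate
12 | propanedioyl dichloride (malonyl dichloride) | O=C(Cl)CC(=O)Cl | starting material
13 | 5-[(7S)-4-(benzyloxy)-5-oxo-2-phenyl-7-(4,4,5,5-tetramethyl-1,3,2-dioxaborolan-2-yl)-5,6,7,8-tetrahydronaphthalen-1-yl]-5-ethoxy-3-oxopent-4-enoyl chloride (not isolated) | O=C1C[C@@H](B3OC(C)(C)C(C)(C)O3)Cc2c1c(OCc1ccccc1)cc(-c1ccccc1)c2C(OCC)=CC(=O)CC(=O)Cl | intermediate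
14 | (S)-8-(benzyloxy)-5-(4-hydroxy-2-oxo-2H-pyran-6-yl)-6-phenyl-3-(4,4,5,5-tetramethyl-1,3,2-dioxaborolan-2-yl)-3,4-dihydronaphthalen-1(2H)-one | O=C1C[C@@H](B3OC(C)(C)C(C)(C)O3)Cc2c1c(OCc1ccccc1)cc(-c1ccccc1)c2-c1cc(O)cc(=O)o1 | intermediate
15 | (S)-8-(benzyloxy)-5-(4-hydroxy-2-oxo-2H-pyran-6-yl)-6-phenyl-3-[(4,4,5,5-tetramethyl-1,3,2-dioxaborolan-2-yl)oxy]-3,4-dihydronaphthalen-1(2H)-one (not isolated) | O=C1C[C@@H](OB3OC(C)(C)C(C)(C)O3)Cc2c1c(OCc1ccccc1)cc(-c1ccccc1)c2-c1cc(O)cc(=O)o1 | intermediate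
16 | (S)-8-(benzyloxy)-3-hydroxy-5-(4-hydroxy-2-oxo-2H-pyran-6-yl)-6-phenyl-3,4-dihydronaphthalen-1(2H)-one | O=C1C[C@@H](O)Cc2c1c(OCc1ccccc1)cc(-c1ccccc1)c2-c1cc(O)cc(=O)o1 | intermediate
17 | wailupemycin F, (S)-3,8-dihydroxy-5-(4-hydroxy-2-oxo-2H-pyran-6-yl)-6-phenyl-3,4-dihydronaphthalen-1(2H)-one | O=C1C[C@@H](O)Cc2c1c(O)cc(-c1ccccc1)c2-c1cc(O)cc(=O)o1 | target

**Totals**

Total step count: 9. Longest linear sequence: 9 steps (1 to 17); compounds 3, 5, 7, 10 and 12 are bought.

**Steps most likely to fail**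

Step 4. The alkyl–rhodium intermediate may undergo β-hydride elimination or protonation before the carbene forms, the vinylboronate may insert with the opposite orientation, the ylide may be lost by carbene insertion into the benzylic O–CH2 group, or the ligand may discriminate the alkene faces poorly. The fallback uses known chemistry only, sets out from 4 and returns at 16.
- Ester 4 is saponified (LiOH, THF/H2O) to 2-(benzyloxy)-4-phenylbenzoic acid F1.
- Carboxylate-directed ortho C–H allylation with allyl acetate ([Ru(p-cymene)Cl2]2, K3PO4, MeCN, 50 °C; only one ortho C–H is present) gives 2-(benzyloxy)-4-phenyl-6-(prop-2-en-1-yl)benzoic acid F2.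
- Methyllithium (Et2O, 0 °C, Me3SiCl quench) converts the acid into 1-[2-(benzyloxy)-4-phenyl-6-(prop-2-en-1-yl)phenyl]ethan-1-one F3.
- Ozonolysis (O3, CH2Cl2, −78 °C, then Me2S) gives 2-[2-acetyl-3-(benzyloxy)-5-phenylphenyl]acetaldehyde F4.
- Intramolecular aldol addition of F4 (pyrrolidine/AcOH, 0 °C) should give racemic 8-(benzyloxy)-3-hydroxy-6-phenyl-3,4-dihydronaphthalen-1(2H)-one F5.
- Preparative chromatography on a chiral stationary phase separates the enantiomers and gives (S)-8-(benzyloxy)-3-hydroxy-6-phenyl-3,4-dihydronaphthalen-1(2H)-one F6.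
- Silylation (t-BuMe2SiCl, imidazole, DMF) gives (S)-8-(benzyloxy)-3-[(tert-butyldimethylsilyl)oxy]-6-phenyl-3,4-dihydronaphthalen-1(2H)-one F7.
- F7 is carried through the conditions of steps 5, 6 and 7 (with 2,6-di-tert-butyl-4-methylpyridine as acid scavenger in the last) to its 5-bromo derivative F8, its 5-(1-ethoxyethenyl) derivative F9 and its 5-(4-hydroxy-2-oxo-2H-pyran-6-yl) derivative F10.
- HF·pyridine (THF, 0 °C) removes the silyl group and gives 16.

Step 7. The enol ether may be hydrolysed by the hydrogen chloride released, may be acylated twice, or the dealkylative lactonisation may stall at the open-chain stage. The fallback sets out from 9 and returns at 14, so it also bypasses step 6.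
- The lithium enolate of tert-butyl acetate (LDA, THF, −78 °C) is added to 3-(trimethylsilyl)propynal to give tert-butyl 3-hydroxy-5-(trimethylsilyl)pent-4-ynoate F11.
- Desilylation (K2CO3, MeOH) gives tert-butyl 3-hydroxypent-4-ynoate F12.
- Sonogashira coupling of 9 with F12 (PdCl2(PPh3)2, copper iodide CuI, Et3N, 70 °C) gives tert-butyl 5-[(7S)-4-(benzyloxy)-5-oxo-2-phenyl-7-(4,4,5,5-tetramethyl-1,3,2-dioxaborolan-2-yl)-5,6,7,8-tetrahydronaphthalen-1-yl]-3-hydroxypent-4-ynoate F13 as a mixture of carbinol epimers.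
- Dess–Martin oxidation gives the corresponding tert-butyl 3-oxopent-4-ynoate F14.
- Gold-catalysed 6-endo-dig cyclisation of the ester carbonyl onto the alkyne ((SPhos)AuNTf2, monovalent gold, MeNO2/AcOH, rt), with loss of isobutene, gives 14.

Step 5. The electrophile may attack C7, or both free positions, instead of the hindered C5 alone. The fallback moves the bromination forward; it sets out from 4 and returns at 9.
- Ester 4 is brominated (NBS, MeCN), where the position para to the benzyloxy group is unhindered and the only alternative lies between benzyloxy and phenyl, to give methyl 2-(benzyloxy)-5-bromo-4-phenylbenzoate F15.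
- The conditions of step 3 convert F15 into 1-[2-(benzyloxy)-5-bromo-4-phenylphenyl]-2-[dimethyl(oxo)-λ6-sulfanylidene]ethan-1-one F16.
- The annulation of step 4 with 7 then has to take place at the C–H bond next to bromine and gives 9 directly.

**Further compounds**

F1 | step 4 | 2-(benzyloxy)-4-phenylbenzoic acid | OC(=O)c1ccc(-c2ccccc2)cc1OCc1ccccc1
F2 | step 4 | 2-(benzyloxy)-4-phenyl-6-(prop-2-en-1-yl)benzoic acid | OC(=O)c1c(CC=C)cc(-c2ccccc2)cc1OCc1ccccc1
F3 | step 4 | 1-[2-(benzyloxy)-4-phenyl-6-(prop-2-en-1-yl)phenyl]ethan-1-one | CC(=O)c1c(CC=C)cc(-c2ccccc2)cc1OCc1ccccc1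
F4 | step 4 | 2-[2-acetyl-3-(benzyloxy)-5-phenylphenyl]acetaldehyde | CC(=O)c1c(CC=O)cc(-c2ccccc2)cc1OCc1ccccc1
F5 | step 4 | racemic 8-(benzyloxy)-3-hydroxy-6-phenyl-3,4-dihydronaphthalen-1(2H)-one | O=C1CC(O)Cc2c1c(OCc1ccccc1)cc(-c1ccccc1)c2
F6 | step 4 | (S)-8-(benzyloxy)-3-hydroxy-6-phenyl-3,4-dihydronaphthalen-1(2H)-one | O=C1C[C@@H](O)Cc2c1c(OCc1ccccc1)cc(-c1ccccc1)c2
F7 | step 4 | (S)-8-(benzyloxy)-3-[(tert-butyldimethylsilyl)oxy]-6-phenyl-3,4-dihydronaphthalen-1(2H)-one | O=C1C[C@@H](O[Si](C)(C)C(C)(C)C)Cc2c1c(OCc1ccccc1)cc(-c1ccccc1)c2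
F8 | step 4 | (S)-8-(benzyloxy)-5-bromo-3-[(tert-butyldimethylsilyl)oxy]-6-phenyl-3,4-dihydronaphthalen-1(2H)-one | O=C1C[C@@H](O[Si](C)(C)C(C)(C)C)Cc2c1c(OCc1ccccc1)cc(-c1ccccc1)c2Br
F9 | step 4 | (S)-8-(benzyloxy)-3-[(tert-butyldimethylsilyl)oxy]-5-(1-ethoxyethenyl)-6-phenyl-3,4-dihydronaphthalen-1(2H)-one | O=C1C[C@@H](O[Si](C)(C)C(C)(C)C)Cc2c1c(OCc1ccccc1)cc(-c1ccccc1)c2C(=C)OCC
F10 | step 4 | (S)-8-(benzyloxy)-3-[(tert-butyldimethylsilyl)oxy]-5-(4-hydroxy-2-oxo-2H-pyran-6-yl)-6-phenyl-3,4-dihydronaphthalen-1(2H)-one | O=C1C[C@@H](O[Si](C)(C)C(C)(C)C)Cc2c1c(OCc1ccccc1)cc(-c1ccccc1)c2-c1cc(O)cc(=O)o1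
F11 | step 7 | tert-butyl 3-hydroxy-5-(trimethylsilyl)pent-4-ynoate | CC(C)(C)OC(=O)CC(O)C#C[Si](C)(C)C
F12 | step 7 | tert-butyl 3-hydroxypent-4-ynoate | CC(C)(C)OC(=O)CC(O)C#C
F13 | step 7 | tert-butyl 5-[(7S)-4-(benzyloxy)-5-oxo-2-phenyl-7-(4,4,5,5-tetramethyl-1,3,2-dioxaborolan-2-yl)-5,6,7,8-tetrahydronaphthalen-1-yl]-3-hydroxypent-4-ynoate | O=C1C[C@@H](B3OC(C)(C)C(C)(C)O3)Cc2c1c(OCc1ccccc1)cc(-c1ccccc1)c2C#CC(O)CC(=O)OC(C)(C)C
F14 | step 7 | tert-butyl 5-[(7S)-4-(benzyloxy)-5-oxo-2-phenyl-7-(4,4,5,5-tetramethyl-1,3,2-dioxaborolan-2-yl)-5,6,7,8-tetrahydronaphthalen-1-yl]-3-oxopent-4-ynoate | O=C1C[C@@H](B3OC(C)(C)C(C)(C)O3)Cc2c1c(OCc1ccccc1)cc(-c1ccccc1)c2C#CC(=O)CC(=O)OC(C)(C)C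
F15 | step 5 | methyl 2-(benzyloxy)-5-bromo-4-phenylbenzoate | COC(=O)c1cc(Br)c(-c2ccccc2)cc1OCc1ccccc1
F16 | step 5 | 1-[2-(benzyloxy)-5-bromo-4-phenylphenyl]-2-[dimethyl(oxo)-λ6-sulfanylidene]ethan-1-one | CS(C)(=O)=CC(=O)c1cc(Br)c(-c2ccccc2)cc1OCc1ccccc1
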